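**Plan**

1. Numbering: C1 (angular-methyl carbon), C2=C3, C4 (isopropyl carbinol), C5 (ring-fusion CH), C6 (ester carbon), C7, C8 (methyl carbinol), C9, C10. Retrosynthetic cuts, in order: the C6–O ester bond, C8–CH3, C6–C7 (seven-membered ring), C1–C10 and C1–CH3 (quaternary centre), and last C4–C5 of the cyclopentene.
2. Enabling feature: the five-membered ring C1–C5 carries the tertiary carbinol C4 (OH, isopropyl), the C2=C3 alkene and the C5 methine. With C1 as a ketone it is a 4-hydroxy-4-isopropylcyclopent-2-enone, the rearrangement product of a 2-furylcarbinol whose other α-carbon bears the isopropyl group.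
3. Forward: lithiated 2-isopropylfuran plus an alkoxyacetaldehyde gives the furylcarbinol; acid-mediated furan-to-cyclopentenone rearrangement forms the first ring. Methyl addition and oxidative transposition, then anti conjugate addition of the C7–C10 chain with enolate triflation and reduction, restore C2=C3. A carbonyl-ene closure of C6–C7 forms the seven-membered ring; C8 ketone plus MeMgBr, C6 oxidation and directed reduction, and vanilloylation finish the route.
4. Stereochemistry: C4 (absolute) from catalyst-controlled conrotation in step 2. C5 by thermodynamic epimerisation α to the ketone, because the rearrangement is expected to place the hydroxyl trans to the side chain, whereas the target needs it cis. C1 by addition anti to the C5 side chain; C8 by equatorial methyl delivery; C6 by hydride delivery directed from the 8α-hydroxyl.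

Key step: step 2

Remark: α is the face of the C1 methyl group, β that of H-5. The enantiomer of the acid that furnishes the (4S) series is the one used.

**Step 1**
Reactants: 1 2-isopropylfuran; 2 (4-methoxybenzyloxy)acetaldehyde
Product: 4 rac-1-(5-isopropylfuran-2-yl)-2-[(4-methoxybenzyl)oxy]ethan-1-ol, via 5-isopropyl-2-furyllithium 3 (not isolated)
Conditions: n-BuLi, THF, 0 → 23 °C; then 2, −78 °C; aq. NH4Cl
Reagents that add atoms: none
Why: α-Lithiation of a 2-alkylfuran at its free α-position followed by 1,2-addition to the aldehyde; the carbinol centre is racemic and is erased in step 2.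

**Step 2**
Reactants: 4 rac-furylcarbinol
Product: 6 (4S,5R)-4-hydroxy-4-isopropyl-5-{[(4-methoxybenzyl)oxy]methyl}cyclopent-2-en-1-one (hydroxyl trans to the side chain), via 1,4-dihydroxypentadienyl cation 5 (not isolated)
Conditions: 3,3′-bis(2,4,6-triisopropylphenyl)-1,1′-binaphthyl-2,2′-diyl hydrogen phosphate (10 mol %, whichever enantiomer leads to the 4S series), H2O (10 equiv), CHCl3, 40 °C
Reagents that add atoms: water, O
Why: Proposed new method: the chiral phosphoric acid ionises the carbinol to a furfuryl cation, water adds at the isopropyl-bearing α-carbon of the furan, the hemiketal opens to the 1,4-dihydroxypentadienyl cation 5, and a thermal 4π conrotatory electrocyclisation joins C4 to C5, the oxyallyl cation giving the enone by proton loss; the closest known reaction types are the racemic Piancatelli rearrangement of 5-alkyl-2-furylcarbinols in aqueous acid and the chiral-phosphoric-acid-catalysed aza-Piancatelli rearrangement with anilines. The only ring formed, the five-membered carbocycle, closes by this conrotatory 4π (Nazarov-like) mode. C4 is set by the sense of conrotation, which the phosphate anion, hydrogen-bonded to both hydroxyl groups of 5 in a contact ion pair, is expected to dictate; C5 is set relative to C4 by conrotation of the cation in which the donor hydroxyl and the side chain both point outward, so the hydroxyl should emerge trans to the side chain, as in the parent reaction. The step needs attack of water at the substituted α-carbon and high enantioselectivity at C4, the one centre that cannot be corrected later: the first is secured because attack at the carbinol carbon only returns 4, the second rests on two-point binding of the cation to the anion. The C5 configuration is not relied upon, since this centre lies α to the new ketone and is equilibrated in step 4.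

**Step 3**
Reactants: 6 hydroxy enone
Product: 7 (4S,5R)-4-isopropyl-5-{[(4-methoxybenzyl)oxy]methyl}-4-[(triethylsilyl)oxy]cyclopent-2-en-1-one
Conditions: Et3SiOTf, 2,6-lutidine, CH2Cl2, −78 → 0 °C
Reagents that add atoms: triethylsilyl trifluoromethanesulfonate, CC[Si](CC)(CC)OS(=O)(=O)C(F)(F)F
Why: Silyl triflate silylation of a hindered tertiary alcohol; the ether blocks retro-aldol opening (which would racemise C4) and later leaves only the C1 carbinol free for the oxidative transposition.

**Step 4**
Reactants: 7 silyl ether (side chain cis to isopropyl)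
Product: 8 (4S,5S)-4-isopropyl-5-{[(4-methoxybenzyl)oxy]methyl}-4-[(triethylsilyl)oxy]cyclopent-2-en-1-one (side chain cis to the silyloxy group)
Conditions: 1,8-diazabicyclo[5.4.0]undec-7-ene (0.3 equiv), toluene, 23 °C
Reagents that add atoms: none
Why: Base-catalysed epimerisation α to the ketone through the dienolate (thermodynamic control) should move the side chain trans to the larger isopropyl group, while β-elimination is disfavoured because it would give an antiaromatic cyclopentadienone.

**Step 5**
Reactants: 8 cis silyl ether
Product: 9 4-isopropyl-1-methyl-5-{[(4-methoxybenzyl)oxy]methyl}-4-[(triethylsilyl)oxy]cyclopent-2-en-1-ol (C4 and C5 as in 8; C1 methyl anti to the side chain)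
Conditions: MeLi, THF, −78 °C; aq. NH4Cl
Reagents that add atoms: methyllithium, [Li]C
Why: 1,2-Addition of methyllithium to the enone carbonyl at low temperature; the new C1 carbinol centre is destroyed in step 6, so its configuration is immaterial.

**Step 6**
Reactants: 9 tertiary allylic alcohol
Product: 10 (4S,5R)-5-isopropyl-4-{[(4-methoxybenzyl)oxy]methyl}-3-methyl-5-[(triethylsilyl)oxy]cyclopent-2-en-1-one (ketone at C3; C1=C2 bearing the methyl)
Conditions: pyridinium chlorochromate, 4 Å molecular sieves, CH2Cl2, 23 °C
Reagents that add atoms: pyridinium chlorochromate, [O-][Cr](=O)(=O)Cl.c1cc[nH+]cc1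
Why: Babler–Dauben oxidative 1,3-transposition: the tertiary allylic chromate ester undergoes a [3,3] shift to C3 and is oxidised to the enone, the silylated C4 oxygen being unable to compete.

**Step 7**
Reactants: 10 transposed enone; 11 4-bromo-2-methylbut-1-ene
Product: 14 5-isopropyl-4-{[(4-methoxybenzyl)oxy]methyl}-3-methyl-3-(3-methylbut-3-en-1-yl)-5-[(triethylsilyl)oxy]cyclopent-1-en-1-yl trifluoromethanesulfonate (new chain trans to the PMB-oxymethyl group), via (3-methylbut-3-en-1-yl)magnesium bromide 12 (not isolated), via bromomagnesium enolate 13 (not isolated)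
Conditions: 11, Mg, THF; then CuBr·SMe2 (20 mol %), 10, THF, −40 °C; then N-(5-chloropyridin-2-yl)bis(trifluoromethanesulfonimide), −40 → 0 °C; aq. NH4Cl
Reagents that add atoms: N-(5-chloropyridin-2-yl)bis(trifluoromethanesulfonimide) (Comins' reagent), FC(F)(F)S(=O)(=O)N(c1ccc(Cl)cn1)S(=O)(=O)C(F)(F)F
Why: Copper-catalysed conjugate addition of the Grignard reagent to the β-methyl enone builds the C1 quaternary centre from the β-face, anti to the adjacent C5 side chain (the α-face also carries the silyloxy group), and the enolate, which can only be the C2=C3 enolate because C4 has no hydrogen, is O-triflated.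

**Step 8**
Reactants: 14 enol triflate
Product: 15 4-isopropyl-1-methyl-1-(3-methylbut-3-en-1-yl)-5-{[(4-methoxybenzyl)oxy]methyl}-4-[(triethylsilyl)oxy]cyclopent-2-ene (target configuration at C1/C4/C5)
Conditions: Pd(OAc)2 (5 mol %), PPh3 (10 mol %), HCO2H, Bu3N, DMF, 60 °C
Reagents that add atoms: none
Why: Palladium-catalysed formate reduction of an enol triflate (oxidative addition to zerovalent palladium, formate exchange, decarboxylation, reductive elimination) returns the C2=C3 alkene and leaves the isolated 1,1-disubstituted alkene alone.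

**Step 9**
Reactants: 15 PMB ether
Product: 16 [4-isopropyl-1-methyl-1-(3-methylbut-3-en-1-yl)-4-(triethylsilyloxy)cyclopent-2-en-5-yl]methanol
Conditions: DDQ, CH2Cl2/pH 7 phosphate buffer, 0 → 23 °C
Reagents that add atoms: none
Why: Oxidative PMB cleavage by DDQ (hydride abstraction at the electron-rich benzylic carbon) under buffered conditions spares the silyl ether and both alkenes.

**Step 10**
Reactants: 16 primary alcohol
Product: 17 4-isopropyl-1-methyl-1-(3-methylbut-3-en-1-yl)-4-(triethylsilyloxy)cyclopent-2-ene-5-carbaldehyde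
Conditions: Dess–Martin periodinane, NaHCO3, CH2Cl2, 0 °C
Reagents that add atoms: none
Why: Dess–Martin oxidation under buffered, non-basic conditions gives the α-branched aldehyde without C5 epimerisation or β-elimination of the silyloxy group.

**Step 11**
Reactants: 17 aldehyde
Product: 18 trans-fused hydroazulene with C6 α-OH; C8 exocyclic methylene; C4 OSiEt3 (C1/C4/C5 as in the target)
Conditions: Me2AlCl (2 equiv), CH2Cl2, −78 → −20 °C
Reagents that add atoms: none
Why: Lewis-acid-promoted intramolecular carbonyl-ene reaction, with the ene unit tethered through its central carbon, forms C6–C7 and the seven-membered ring with hydrogen transfer from the C8 methyl; the trans fusion follows from the fixed C1 and C5 centres, and the C6 hydroxyl is expected axial (α) because the carbonyl oxygen must sit over the transferring hydrogen, a centre that is in any case reset in steps 14 and 15.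

**Step 12**
Reactants: 18 methylene alcohol
Product: 20 C6 α-hydroxy C8 ketone, via triol 19 (not isolated)
Conditions: OsO4 (2 mol %), NaIO4, 2,6-lutidine, dioxane/H2O, 23 °C
Reagents that add atoms: osmium tetroxide, O=[Os](=O)(=O)=O; sodium periodate, [Na+].[O-]I(=O)(=O)=O
Why: Lemieux–Johnson cleavage (dihydroxylation, then periodate glycol scission); the exocyclic 1,1-disubstituted alkene is far more accessible than the C2=C3 alkene flanked by two fully substituted carbons.

**Step 13**
Reactants: 20 hydroxy ketone
Product: 21 C6 α-OH; C8 α-OH/β-CH3 diol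
Conditions: MeMgBr (4 equiv), THF, −78 → −20 °C; aq. NH4Cl
Reagents that add atoms: methylmagnesium bromide, C[Mg]Br
Why: Grignard addition to the cycloheptanone, with methyl expected to enter equatorially from the β-face, away from the axial C6 alkoxide and the α-face angular methyl, which gives the 8α-hydroxy-8β-methyl carbinol.

**Step 14**
Reactants: 21 diol
Product: 22 C6 ketone with C8 α-OH
Conditions: Dess–Martin periodinane, NaHCO3, CH2Cl2, 0 → 23 °C
Reagents that add atoms: none
Why: Dess–Martin oxidation of the only secondary alcohol gives the β-hydroxy ketone under non-basic conditions that avoid retro-aldol cleavage and elimination of the C4 silyloxy group.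

**Step 15**
Reactants: 22 β-hydroxy ketone
Product: 23 C6 β-OH; C8 α-OH diol (C4 OSiEt3)
Conditions: Me4NBH(OAc)3, MeCN/AcOH, −30 °C
Reagents that add atoms: none
Why: Evans–Saksena hydroxyl-directed reduction: the borohydride exchanges onto the axial 8α-hydroxyl and delivers hydride intramolecularly to the α-face of C6, giving the 6β (trans-1,3) alcohol.

**Step 16**
Reactants: 24 vanillic acid
Product: 26 4-[(tert-butyldimethylsilyl)oxy]-3-methoxybenzoic acid, via bis-silyl derivative 25 (not isolated)
Conditions: t-BuMe2SiCl (2.5 equiv), imidazole, DMF, 23 °C; then AcOH/THF/H2O, 23 °C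
Reagents that add atoms: tert-butyldimethylsilyl chloride, CC(C)(C)[Si](C)(C)Cl
Why: Exhaustive silylation of acid and phenol followed by selective hydrolysis of the labile silyl ester leaves the aryl silyl ether.

**Step 17**
Reactants: 23 diol; 26 protected vanillic acid
Product: 27 C6 4-(tert-butyldimethylsilyloxy)-3-methoxybenzoate of 23
Conditions: N,N′-dicyclohexylcarbodiimide, 4-(dimethylamino)pyridine, CH2Cl2, 23 °C
Reagents that add atoms: none
Why: Steglich esterification acylates the only secondary hydroxyl; the tertiary C8 hydroxyl and the silylated C4 oxygen do not react.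

**Step 18**
Reactants: 27 protected ester
Product: 28 target CNP0113302.1
Conditions: Bu4NF, AcOH, THF, 0 → 23 °C
Reagents that add atoms: none
Why: Fluoride-mediated desilylation removes the aryl and the tertiary silyl ether in one operation, buffered with acetic acid so that the benzoate ester is neither cleaved nor migrated.

**Compound list**

1 | 2-isopropylfuran | CC(C)c1ccco1 | starting material
2 | (4-methoxybenzyloxy)acetaldehyde | COc1ccc(COCC=O)cc1 | starting material
3 | 5-isopropyl-2-furyllithium | [Li]c1ccc(o1)C(C)C | intermediate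
4 | rac-1-(5-isopropylfuran-2-yl)-2-[(4-methoxybenzyl)oxy]ethan-1-ol | CC(C)c1ccc(o1)C(O)COCc1ccc(OC)cc1 | intermediate
5 | 1,4-dihydroxypentadienyl cation (drawn as the O-protonated (Z)-enone enol) | CC(C)C(=[OH+])/C=C\C(O)=CCOCc1ccc(OC)cc1 | intermediate
6 | (4S,5R)-4-hydroxy-4-isopropyl-5-{[(4-methoxybenzyl)oxy]methyl}cyclopent-2-en-1-one (OH trans to side chain) | O=C1C=C[C@@](O)(C(C)C)[C@H]1COCc1ccc(OC)cc1 | intermediate
7 | (4S,5R)-4-isopropyl-5-{[(4-methoxybenzyl)oxy]methyl}-4-[(triethylsilyl)oxy]cyclopent-2-en-1-one | O=C1C=C[C@@](O[Si](CC)(CC)CC)(C(C)C)[C@H]1COCc1ccc(OC)cc1 | intermediate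
8 | (4S,5S)-4-isopropyl-5-{[(4-methoxybenzyl)oxy]methyl}-4-[(triethylsilyl)oxy]cyclopent-2-en-1-one (silyloxy cis to side chain) | O=C1C=C[C@@](O[Si](CC)(CC)CC)(C(C)C)[C@@H]1COCc1ccc(OC)cc1 | intermediate
9 | 4-isopropyl-1-methyl-5-{[(4-methoxybenzyl)oxy]methyl}-4-[(triethylsilyl)oxy]cyclopent-2-en-1-ol (C1 methyl anti to side chain) | C[C@@]1(O)C=C[C@@](O[Si](CC)(CC)CC)(C(C)C)[C@@H]1COCc1ccc(OC)cc1 | intermediate
10 | (4S,5R)-5-isopropyl-4-{[(4-methoxybenzyl)oxy]methyl}-3-methyl-5-[(triethylsilyl)oxy]cyclopent-2-en-1-one | CC1=CC(=O)[C@@](O[Si](CC)(CC)CC)(C(C)C)[C@@H]1COCc1ccc(OC)cc1 | intermediate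
11 | 4-bromo-2-methylbut-1-ene | C=C(C)CCBr | starting material
12 | (3-methylbut-3-en-1-yl)magnesium bromide | C=C(C)CC[Mg]Br | intermediate
13 | bromomagnesium C2=C3 enolate of the conjugate adduct | C=C(C)CC[C@@]1(C)C=C(O[Mg]Br)[C@@](O[Si](CC)(CC)CC)(C(C)C)[C@@H]1COCc1ccc(OC)cc1 | intermediate
14 | C3 enol triflate with the C1 quaternary centre (chain β, methyl α) | C=C(C)CC[C@@]1(C)C=C(OS(=O)(=O)C(F)(F)F)[C@@](O[Si](CC)(CC)CC)(C(C)C)[C@@H]1COCc1ccc(OC)cc1 | intermediate
15 | cyclopent-2-ene with C1 (methyl, 3-methylbut-3-enyl), C4 (OSiEt3, isopropyl), C5 (CH2OPMB) | C=C(C)CC[C@@]1(C)C=C[C@@](O[Si](CC)(CC)CC)(C(C)C)[C@@H]1COCc1ccc(OC)cc1 | intermediate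
16 | primary alcohol from 15 (C5 CH2OH) | C=C(C)CC[C@@]1(C)C=C[C@@](O[Si](CC)(CC)CC)(C(C)C)[C@@H]1CO | intermediate
17 | C6 aldehyde | C=C(C)CC[C@@]1(C)C=C[C@@](O[Si](CC)(CC)CC)(C(C)C)[C@@H]1C=O | intermediate
18 | trans-fused hydroazulene: C6 α-OH, C8 exocyclic methylene, C4 OSiEt3 | O[C@@H]1CC(=C)CC[C@@]2(C)C=C[C@@](O[Si](CC)(CC)CC)(C(C)C)[C@H]12 | intermediate
19 | triol: C6 α-OH, C8 (OH)(CH2OH), either C8 configuration | O[C@@H]1CC(O)(CO)CC[C@@]2(C)C=C[C@@](O[Si](CC)(CC)CC)(C(C)C)[C@H]12 | intermediate
20 | C6 α-hydroxy C8 ketone | O[C@@H]1CC(=O)CC[C@@]2(C)C=C[C@@](O[Si](CC)(CC)CC)(C(C)C)[C@H]12 | intermediate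
21 | diol: C6 α-OH; C8 α-OH, β-CH3 | O[C@@H]1C[C@](C)(O)CC[C@@]2(C)C=C[C@@](O[Si](CC)(CC)CC)(C(C)C)[C@H]12 | intermediate
22 | C6 ketone; C8 α-OH, β-CH3 | O=C1C[C@](C)(O)CC[C@@]2(C)C=C[C@@](O[Si](CC)(CC)CC)(C(C)C)[C@H]12 | intermediate
23 | diol: C6 β-OH; C8 α-OH, β-CH3; C4 OSiEt3 | O[C@H]1C[C@](C)(O)CC[C@@]2(C)C=C[C@@](O[Si](CC)(CC)CC)(C(C)C)[C@H]12 | intermediate
24 | vanillic acid | COc1cc(C(=O)O)ccc1O | starting material
25 | tert-butyldimethylsilyl 4-[(tert-butyldimethylsilyl)oxy]-3-methoxybenzoate | COc1cc(C(=O)O[Si](C)(C)C(C)(C)C)ccc1O[Si](C)(C)C(C)(C)C | intermediate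
26 | 4-[(tert-butyldimethylsilyl)oxy]-3-methoxybenzoic acid | COc1cc(C(=O)O)ccc1O[Si](C)(C)C(C)(C)C | intermediate
27 | C6 ester of 23 with 26 (aryl O-TBS, C4 O-TES) | COc1cc(C(=O)O[C@H]2C[C@](C)(O)CC[C@@]3(C)C=C[C@@](O[Si](CC)(CC)CC)(C(C)C)[C@H]23)ccc1O[Si](C)(C)C(C)(C)C | intermediate
28 | (3S,3aS,4S,6R,8aS)-3,6-dihydroxy-6,8a-dimethyl-3-(propan-2-yl)-3,3a,4,5,6,7,8,8a-octahydroazulen-4-yl 4-hydroxy-3-methoxybenzoate (1S,4S,5S,6S,8R in the numbering used here) | COc1cc(C(=O)O[C@H]2C[C@](C)(O)CC[C@@]3(C)C=C[C@@](O)(C(C)C)[C@H]23)ccc1O | target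

**Step count**

Total: 18 steps. Longest linear sequence: 17 steps (steps 1–15, 17 and 18); step 16 is a one-step side branch.

**Steps most likely to fail**

- **Step 2** (the step flagged as new). The ion pair may give low enantioselectivity, and water may compete poorly with oligomerisation of the furfuryl cation or with proton loss from the isopropyl group. The fallback sets out from 4 and uses the known racemic catalysis: Dy(OTf)3 (10 mol %), t-BuOH/H2O, 80 °C. This gives 6 as the racemate, i.e. together with (4R,5S)-4-hydroxy-4-isopropyl-5-{[(4-methoxybenzyl)oxy]methyl}cyclopent-2-en-1-one F1. Preparative chromatography on a chiral stationary phase (cellulose tris(3,5-dimethylphenylcarbamate)) separates the two, and the route is rejoined at 6.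

- **Step 11.** Ionisation of the tertiary allylic silyl ether, chloride capture of a C8 cation (Prins pathway) or epimerisation of the aldehyde at C5 may outrun the ene closure. The fallback leaves the cationic ene manifold and sets out from alcohol 16. Lemieux–Johnson cleavage of the isopropenyl group (OsO4 cat., NaIO4) gives the hydroxy methyl ketone F2, and Dess–Martin oxidation gives the keto aldehyde F3. Kinetic enolisation of the methyl ketone on its methyl side with Bu2BOTf/iPr2NEt at −78 °C, then intramolecular boron aldol addition to the aldehyde and work-up with H2O2/pH 7 buffer, closes the seven-membered ring. The route is rejoined at hydroxy ketone 20; either C6 epimer serves because C6 is reset in steps 14 and 15.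

- **Step 13.** Facial selectivity in the addition to the cycloheptanone may be poor (methyl entering from the α-face gives the C8 epimer), or the magnesium aldolate may open by retro-aldol. The fallback delivers oxygen instead of carbon and sets out from 18. VO(acac)2 (cat.) with t-BuOOH epoxidises the exocyclic alkene on the α-face under direction of the axial 6α-hydroxyl, giving the spiro-epoxide F4. LiEt3BH opens it at the methylene carbon, and the route is rejoined at diol 21.

**Further compounds**

F1 | step 2 | (4R,5S)-4-hydroxy-4-isopropyl-5-{[(4-methoxybenzyl)oxy]methyl}cyclopent-2-en-1-one (enantiomer of 6) | O=C1C=C[C@](O)(C(C)C)[C@@H]1COCc1ccc(OC)cc1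
F2 | step 11 | hydroxy methyl ketone: C5 CH2OH, C1 3-oxobutyl chain, C4 OSiEt3 | CC(=O)CC[C@@]1(C)C=C[C@@](O[Si](CC)(CC)CC)(C(C)C)[C@@H]1CO
F3 | step 11 | keto aldehyde: C6 aldehyde, C8 methyl ketone | CC(=O)CC[C@@]1(C)C=C[C@@](O[Si](CC)(CC)CC)(C(C)C)[C@@H]1C=O
F4 | step 13 | spiro-epoxide: C6 α-OH, C8 α-O/β-CH2 oxirane | O[C@@H]1C[C@]3(OC3)CC[C@@]2(C)C=C[C@@](O[Si](CC)(CC)CC)(C(C)C)[C@H]12
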